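## Retrosynthetic overview

1. Late operations (global desilylation, C12 allylic alcohol to acid, C8 acylation with acid 32) lead back to cyclohexanol 27.
2. C5–C6 (key): in the ring C5–C6–C7–C8–C9–C10 the carbinol C6 is vicinal to C5, which carries the 1,1-disubstituted alkene C4(=C3H2)–C15H2O. This homoallylic alcohol array O–C6–C5–C4=C3, with all substituents on C5–C8 equatorial, is the retron of an intramolecular carbonyl-ene reaction of open-chain aldehyde 26; a C–H bond of the C3 methyl group is the only activating group.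
3. C7–C8: Evans syn aldol of imide 21 (fragment 2: C6, C7, C11–C13) with aldehyde 13 (fragment 1).
4. C5–C10: copper-catalysed enantioselective SN2' substitution of allylic phosphate 10 by (Z)-alkenylboronate 5 creates the quaternary C10 and its vinyl group.
5. Ring order: the cyclohexane is the only ring and is closed once, in step 16, after all other skeletal bonds are in place.

Key step: step 16

Numbering used below (elemane numbers): C10 = quaternary carbon (C14 methyl, C1=C2 vinyl); C9 = ring CH2; C8 = acyloxy carbon; C7 bears C11(=C13H2)–C12; C6 = carbinol; C5 bears C4(=C3H2)–C15. TBS = tert-butyldimethylsilyl, TBDPS = tert-butyldiphenylsilyl, TES = triethylsilyl, PMB = 4-methoxybenzyl, pin = pinacolato.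

Assumption: in step 6 the antipode of the chiral ligand that delivers the (S) quaternary centre is used; both antipodes are accessible in the same way.

## Route

Step 1
Reactants: 1 prop-2-yn-1-ol
Product: 3 (Z)-3-iodo-2-methylprop-2-en-1-ol, via alkenylmagnesium alkoxide 2 (not isolated)
Conditions: MeMgBr (2.5 equiv), CuI (10 mol %), THF, −10 °C → rt; then I2, −78 → 0 °C
Reagents that add atoms: methylmagnesium bromide, C[Mg]Br; iodine, II
Why: Copper-catalysed anti-carbomagnesiation of the propargylic alkoxide gives a five-membered alkenylmagnesium chelate, so magnesium (then iodine, by iodinolysis with retention) ends cis to the CH2O group and methyl goes to the internal carbon, which fixes the Z geometry needed in step 16.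

Step 2
Reactants: 3 (Z)-3-iodo-2-methylprop-2-en-1-ol
Product: 4 TBDPS ether of 3
Conditions: TBDPSCl, imidazole, CH2Cl2, 0 °C → rt
Reagents that add atoms: tert-butyl(chloro)diphenylsilane, Cl[Si](c1ccccc1)(c1ccccc1)C(C)(C)C
Why: Silyl ether formation on a primary allylic alcohol; the robust TBDPS group should survive all later acidic and Lewis acidic steps.

Step 3
Reactants: 4 TBDPS ether of 3
Product: 5 (Z)-alkenylboronic acid pinacol ester
Conditions: B2pin2, PdCl2(PPh3)2 (3 mol %), PPh3, KOPh, toluene, 50 °C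
Reagents that add atoms: bis(pinacolato)diboron, CC1(C)OB(OC1(C)C)B1OC(C)(C)C(C)(C)O1
Why: Miyaura borylation of an alkenyl iodide (oxidative addition, boryl transfer, reductive elimination) keeps the double-bond geometry, and the weak base KOPh should suppress Suzuki homocoupling.

Step 4
Reactants: 6 (but-3-yn-1-yloxy)(tert-butyl)dimethylsilane
Product: 9 (E)-5-(TBS-oxy)-3-methylpent-2-en-1-ol, via alkenylalane 7 (not isolated), via lithium alkenylaluminate 8 (not isolated)
Conditions: Me3Al, Cp2ZrCl2 (20 mol %), CH2Cl2, 0 °C → rt; n-BuLi, THF, −78 °C; (CH2O)n, −78 °C → rt; aqueous work-up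
Reagents that add atoms: trimethylaluminium, C[Al](C)C; paraformaldehyde (as formaldehyde), C=O
Why: Zirconium-catalysed methylalumination adds methyl and aluminium syn across the terminal alkyne with aluminium on the terminal carbon, and the derived aluminate is hydroxymethylated with retention, giving the E trisubstituted allylic alcohol.

Step 5
Reactants: 9 (E)-5-(TBS-oxy)-3-methylpent-2-en-1-ol
Product: 10 allylic diethyl phosphate
Conditions: ClP(O)(OEt)2, Et3N, DMAP (cat.), CH2Cl2, 0 °C
Reagents that add atoms: diethyl chlorophosphate, CCOP(=O)(Cl)OCC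
Why: O-Phosphorylation of the primary allylic alcohol installs the leaving group required for copper-catalysed allylic substitution.

Step 6
Reactants: 5 (Z)-alkenylboronic acid pinacol ester; 10 allylic diethyl phosphate
Product: 11 (S)-1,4-diene bis-silyl ether
Conditions: CuCl (5 mol %), chiral sulfonate-bearing imidazolinium salt (N-heterocyclic carbene precursor, 5.5 mol %), NaOMe (1.5 equiv), THF, 22 → 50 °C
Reagents that add atoms: none
Why: Copper-catalysed enantioselective allylic substitution: the methoxide-activated boronate passes its alkenyl group with retention to the chiral carbene–copper centre, which adds in the SN2' sense to the γ,γ-disubstituted terminus of 10, so the catalyst's face selection sets the quaternary C10 as (S) and the leaving terminus becomes the vinyl group.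

Step 7
Reactants: 11 (S)-1,4-diene bis-silyl ether
Product: 12 (S)-primary alcohol
Conditions: PPTS (cat.), MeOH, rt
Reagents that add atoms: none
Why: Selective desilylation: acid-catalysed methanolysis removes the primary alkyl TBS ether much faster than the bulkier allylic TBDPS ether.

Step 8
Reactants: 12 (S)-primary alcohol
Product: 13 (S)-aldehyde (fragment 1)
Conditions: Dess–Martin periodinane, CH2Cl2, 0 °C → rt
Reagents that add atoms: none
Why: Dess–Martin oxidation gives the aldehyde under neutral conditions; the β-quaternary aldehyde has no α stereocentre to lose.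

Step 9
Reactants: 14 4-methoxybenzyl alcohol; 15 3-chloro-2-(chloromethyl)prop-1-ene
Product: 16 PMB 2-(chloromethyl)allyl ether
Conditions: NaOH (50 % aq.), Bu4NHSO4 (5 mol %), toluene, rt; 15 in excess (3 equiv)
Reagents that add atoms: none
Why: Phase-transfer Williamson etherification; excess 15 limits double substitution, and SN2 and SN2' attack give the same product because 15 is symmetric.

Step 10
Reactants: 16 PMB 2-(chloromethyl)allyl ether
Product: 18 3-(PMB-oxymethyl)but-3-enoic acid, via allylmagnesium chloride 17 (not isolated)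
Conditions: Mg turnings, THF, 0 °C (slow addition, dilute); CO2, −78 °C → rt; aq. HCl to pH 3
Reagents that add atoms: carbon dioxide, O=C=O
Why: Grignard formation and carboxylation give the β,γ-unsaturated acid; the symmetric 2-substituted allyl unit makes the site of CO2 capture irrelevant.

Step 11
Reactants: 18 3-(PMB-oxymethyl)but-3-enoic acid; 19 (R)-4-benzyloxazolidin-2-one
Product: 21 N-acyl oxazolidinone (fragment 2), via mixed pivalic anhydride 20 (not isolated)
Conditions: t-BuCOCl, Et3N, THF, −20 °C; then 19, LiCl, −20 °C → rt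
Reagents that add atoms: none
Why: N-Acylation through the mixed anhydride with LiCl activation avoids strong base, so the β,γ double bond should not move into conjugation.

Step 12
Reactants: 21 N-acyl oxazolidinone (fragment 2); 13 (S)-aldehyde (fragment 1)
Product: 23 syn-aldol adduct, via Z boron enolate 22 (not isolated)
Conditions: Bu2BOTf, i-Pr2NEt, CH2Cl2, −78 → 0 °C; 13, −78 → 0 °C; pH 7 buffer, MeOH, H2O2, 0 °C
Reagents that add atoms: none
Why: Evans syn aldol reaction: the Z boron enolate reacts through a chair Zimmerman–Traxler transition state in which the (R)-benzyl group of the auxiliary blocks one enolate face, setting C7 (R) and C8 (S) syn under reagent control irrespective of the remote C10 centre.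

Step 13
Reactants: 23 syn-aldol adduct
Product: 24 C8 triethylsilyl ether
Conditions: Et3SiOTf, 2,6-lutidine, CH2Cl2, −78 °C
Reagents that add atoms: triethylsilyl triflate, CC[Si](CC)(CC)OS(=O)(=O)C(F)(F)F
Why: Silyl ether formation at the β-hydroxyl prevents retro-aldol cleavage and chelation in the following steps.

Step 14
Reactants: 24 C8 triethylsilyl ether
Product: 25 primary alcohol
Conditions: LiBH4, H2O (1 equiv), Et2O, 0 °C
Reagents that add atoms: none
Why: Reductive cleavage of the N-acyl oxazolidinone: hydride attacks the exocyclic imide carbonyl and releases the auxiliary without touching C7.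

Step 15
Reactants: 25 primary alcohol
Product: 26 aldehyde (ene precursor)
Conditions: Dess–Martin periodinane, NaHCO3, CH2Cl2, 0 °C; used at once
Reagents that add atoms: none
Why: Buffered Dess–Martin oxidation gives the β,γ-unsaturated aldehyde without acid or base that could epimerise C7 or move the double bond.

Step 16
Reactants: 26 aldehyde (ene precursor)
Product: 27 cyclohexanol
Conditions: Me2AlCl (1.5 equiv), CH2Cl2 (0.01 M), −78 → −40 °C; then aq. potassium sodium tartrate
Reagents that add atoms: none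
Why: Me2AlCl binds the aldehyde oxygen and C6 is attacked by C5 of the Z trisubstituted alkene while a hydrogen of the C3 methyl group passes to oxygen through a six-membered array, so the C5–C6 bond, the C4=C3 methylene group and the C6 hydroxyl arise together (concerted or nearly concerted carbonyl-ene reaction). The closest known reaction type is the Lewis-acid-promoted intramolecular carbonyl-ene cyclisation of 6-enals, as in citronellal to isopulegol. The cyclohexane C5–C6–C7–C8–C9–C10 closes in a 6-exo-trig mode at the carbonyl carbon, with C4 left exocyclic, through a chair-like transition state. C6 and C5 are set by that chair: the existing C7 side chain and C8 silyloxy group lie equatorial, which puts the C10 methyl axial, so the aluminium-bound oxygen must be equatorial (an axial one would clash 1,3-diaxially with that methyl) and C4 is equatorial, giving the trans C5/C6 pair with R configuration at both. The step needs hydrogen transfer from C3 rather than C15 and trans diastereoselectivity, and both follow from the Z geometry, because only the group on C4 that is trans to C10 (the methyl) can reach an equatorial oxygen. The vinyl group on C10 has no allylic hydrogen and the alkene on C7 cannot reach C6, while the low temperature and Me2AlCl as proton scavenger should protect C7 and the silyl and PMB ethers.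

Step 17
Reactants: 27 cyclohexanol
Product: 28 C6 TBS ether
Conditions: t-BuMe2SiOTf, 2,6-lutidine, CH2Cl2, 0 °C → rt
Reagents that add atoms: tert-butyldimethylsilyl triflate, CC(C)(C)[Si](C)(C)OS(=O)(=O)C(F)(F)F
Why: Silyl ether formation with the reactive triflate caps the hindered equatorial C6 hydroxyl so that it can neither lactonise onto C12 nor compete for acylation later.

Step 18
Reactants: 28 C6 TBS ether
Product: 29 C8 alcohol
Conditions: PPTS, MeOH/CH2Cl2, 0 °C → rt
Reagents that add atoms: none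
Why: Selective desilylation: acidic methanolysis cleaves the triethylsilyl ether, whereas the TBS and TBDPS ethers react orders of magnitude more slowly.

Step 19
Reactants: 30 ethyl 2-(hydroxymethyl)acrylate
Product: 31 TBS ether of 30
Conditions: t-BuMe2SiCl, imidazole, CH2Cl2, 0 °C → rt
Reagents that add atoms: tert-butyl(chloro)dimethylsilane, CC(C)(C)[Si](C)(C)Cl
Why: Silyl ether formation protects the primary allylic hydroxyl of the side chain.

Step 20
Reactants: 31 TBS ether of 30
Product: 32 2-(TBS-oxymethyl)acrylic acid (fragment 3)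
Conditions: LiOH, THF/H2O, 0 °C; then cold aq. HCl to pH 3–4
Reagents that add atoms: lithium hydroxide, [Li+].[OH-]
Why: Ester hydrolysis at 0 °C followed by mild acidification should give the acid with the TBS ether intact.

Step 21
Reactants: 29 C8 alcohol; 32 2-(TBS-oxymethyl)acrylic acid (fragment 3)
Product: 34 C8 ester, via mixed trichlorobenzoic anhydride 33 (not isolated)
Conditions: 2,4,6-trichlorobenzoyl chloride, Et3N, toluene, rt; then 29, DMAP, toluene, 0 °C → rt
Reagents that add atoms: none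
Why: Yamaguchi esterification: DMAP attacks the acrylic carbonyl of the mixed anhydride and the acyl group passes to the only free hydroxyl, at C8, with no change at any stereocentre.

Step 22
Reactants: 34 C8 ester
Product: 35 C12 alcohol
Conditions: DDQ, CH2Cl2/pH 7 buffer, 0 °C
Reagents that add atoms: none
Why: Oxidative PMB ether cleavage (hydride abstraction to the oxocarbenium ion, then hydrolysis) frees the C12 allylic alcohol and leaves silyl ethers and alkenes untouched.

Step 23
Reactants: 35 C12 alcohol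
Product: 37 C12 acid, via C12 enal 36 (not isolated)
Conditions: MnO2, CH2Cl2, rt, filtration; then NaClO2, NaH2PO4, 2-methylbut-2-ene, t-BuOH/H2O, 0 °C → rt
Reagents that add atoms: sodium chlorite, [Na+].[O-]Cl=O
Why: MnO2 oxidises only the free allylic alcohol to the 2-substituted acrolein, and Pinnick oxidation with an alkene scavenger converts it into the acrylic acid without touching C7 or the other alkenes.

Step 24
Reactants: 37 C12 acid
Product: 38 target CNP0509685.1
Conditions: HF·pyridine, excess pyridine, THF, 0 °C → rt; work-up at pH 5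
Reagents that add atoms: none
Why: Fluoride-mediated desilylation removes the three silyl ethers; the carboxylic acid is already free and the medium is buffered, so closure of the C6 hydroxyl onto C12 to a lactone should be slow.

## Compound list

1 | prop-2-yn-1-ol | C#CCO | starting material
2 | bromo[(1Z)-3-(bromomagnesiooxy)-2-methylprop-1-en-1-yl]magnesium | Br[Mg]/C=C(/C)CO[Mg]Br | intermediate
3 | (2Z)-3-iodo-2-methylprop-2-en-1-ol | I/C=C(/C)CO | intermediate
4 | tert-butyl{[(2Z)-3-iodo-2-methylprop-2-en-1-yl]oxy}diphenylsilane | I/C=C(/C)CO[Si](c1ccccc1)(c1ccccc1)C(C)(C)C | intermediate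
5 | tert-butyl{[(2Z)-2-methyl-3-(4,4,5,5-tetramethyl-1,3,2-dioxaborolan-2-yl)prop-2-en-1-yl]oxy}diphenylsilane | CC1(C)OB(/C=C(/C)CO[Si](c2ccccc2)(c2ccccc2)C(C)(C)C)OC1(C)C | intermediate
6 | (but-3-yn-1-yloxy)(tert-butyl)dimethylsilane | C#CCCO[Si](C)(C)C(C)(C)C | starting material
7 | [(1E)-4-{[tert-butyl(dimethyl)silyl]oxy}-2-methylbut-1-en-1-yl]dimethylalumane | C[Al](C)/C=C(\C)CCO[Si](C)(C)C(C)(C)C | intermediate
8 | lithium butyl[(1E)-4-{[tert-butyl(dimethyl)silyl]oxy}-2-methylbut-1-en-1-yl]dimethylaluminate | [Li+].CCCC[Al-](C)(C)/C=C(\C)CCO[Si](C)(C)C(C)(C)C | intermediate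
9 | (2E)-5-{[tert-butyl(dimethyl)silyl]oxy}-3-methylpent-2-en-1-ol | OC/C=C(\C)CCO[Si](C)(C)C(C)(C)C | intermediate
10 | (2E)-5-{[tert-butyl(dimethyl)silyl]oxy}-3-methylpent-2-en-1-yl diethyl phosphate | CCOP(=O)(OCC)OC/C=C(\C)CCO[Si](C)(C)C(C)(C)C | intermediate
11 | tert-butyl{[(2Z,4S)-4-(2-{[tert-butyl(dimethyl)silyl]oxy}ethyl)-2,4-dimethylhexa-2,5-dien-1-yl]oxy}diphenylsilane | C=C[C@](/C=C(/C)CO[Si](c1ccccc1)(c1ccccc1)C(C)(C)C)(C)CCO[Si](C)(C)C(C)(C)C | intermediate
12 | (3S,4Z)-6-{[tert-butyl(diphenyl)silyl]oxy}-3-ethenyl-3,5-dimethylhex-4-en-1-ol | C=C[C@](/C=C(/C)CO[Si](c1ccccc1)(c1ccccc1)C(C)(C)C)(C)CCO | intermediate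
13 | (3S,4Z)-6-{[tert-butyl(diphenyl)silyl]oxy}-3-ethenyl-3,5-dimethylhex-4-enal | C=C[C@](/C=C(/C)CO[Si](c1ccccc1)(c1ccccc1)C(C)(C)C)(C)CC=O | intermediate
14 | (4-methoxyphenyl)methanol | COc1ccc(CO)cc1 | starting material
15 | 3-chloro-2-(chloromethyl)prop-1-ene | C=C(CCl)CCl | starting material
16 | 1-({[2-(chloromethyl)prop-2-en-1-yl]oxy}methyl)-4-methoxybenzene | C=C(CCl)COCc1ccc(OC)cc1 | intermediate
17 | chloro(2-{[(4-methoxybenzyl)oxy]methyl}prop-2-en-1-yl)magnesium | C=C(C[Mg]Cl)COCc1ccc(OC)cc1 | intermediate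
18 | 3-{[(4-methoxybenzyl)oxy]methyl}but-3-enoic acid | C=C(COCc1ccc(OC)cc1)CC(=O)O | intermediate
19 | (4R)-4-benzyl-1,3-oxazolidin-2-one | O=C1N[C@H](Cc2ccccc2)CO1 | starting material
20 | 2,2-dimethylpropanoic 3-{[(4-methoxybenzyl)oxy]methyl}but-3-enoic anhydride | C=C(COCc1ccc(OC)cc1)CC(=O)OC(=O)C(C)(C)C | intermediate
21 | (4R)-4-benzyl-3-(3-{[(4-methoxybenzyl)oxy]methyl}but-3-enoyl)-1,3-oxazolidin-2-one | C=C(COCc1ccc(OC)cc1)CC(=O)N1[C@H](Cc2ccccc2)COC1=O | intermediate
22 | (Z)-dibutylboron enolate of 21 (O–B and the propenyl group cis) | C=C(COCc1ccc(OC)cc1)/C=C(\OB(CCCC)CCCC)N1[C@H](Cc2ccccc2)COC1=O | intermediate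
23 | (4R)-4-benzyl-3-[(2R,3S,5S,6Z)-8-{[tert-butyl(diphenyl)silyl]oxy}-5-ethenyl-3-hydroxy-2-{3-[(4-methoxybenzyl)oxy]prop-1-en-2-yl}-5,7-dimethyloct-6-enoyl]-1,3-oxazolidin-2-one | C=C[C@](/C=C(/C)CO[Si](c1ccccc1)(c1ccccc1)C(C)(C)C)(C)C[C@H](O)[C@@H](C(=C)COCc1ccc(OC)cc1)C(=O)N1[C@H](Cc2ccccc2)COC1=O | intermediate
24 | (4R)-4-benzyl-3-[(2R,3S,5S,6Z)-8-{[tert-butyl(diphenyl)silyl]oxy}-5-ethenyl-2-{3-[(4-methoxybenzyl)oxy]prop-1-en-2-yl}-5,7-dimethyl-3-[(triethylsilyl)oxy]oct-6-enoyl]-1,3-oxazolidin-2-one | C=C[C@](/C=C(/C)CO[Si](c1ccccc1)(c1ccccc1)C(C)(C)C)(C)C[C@H](O[Si](CC)(CC)CC)[C@@H](C(=C)COCc1ccc(OC)cc1)C(=O)N1[C@H](Cc2ccccc2)COC1=O | intermediate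
25 | (2S,3S,5S,6Z)-8-{[tert-butyl(diphenyl)silyl]oxy}-5-ethenyl-2-{3-[(4-methoxybenzyl)oxy]prop-1-en-2-yl}-5,7-dimethyl-3-[(triethylsilyl)oxy]oct-6-en-1-ol | C=C[C@](/C=C(/C)CO[Si](c1ccccc1)(c1ccccc1)C(C)(C)C)(C)C[C@H](O[Si](CC)(CC)CC)[C@@H](C(=C)COCc1ccc(OC)cc1)CO | intermediate
26 | (2R,3S,5S,6Z)-8-{[tert-butyl(diphenyl)silyl]oxy}-5-ethenyl-2-{3-[(4-methoxybenzyl)oxy]prop-1-en-2-yl}-5,7-dimethyl-3-[(triethylsilyl)oxy]oct-6-enal | C=C[C@](/C=C(/C)CO[Si](c1ccccc1)(c1ccccc1)C(C)(C)C)(C)C[C@H](O[Si](CC)(CC)CC)[C@@H](C(=C)COCc1ccc(OC)cc1)C=O | intermediate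
27 | (5R,6R,7S,8S,10S)-15-[(tert-butyldiphenylsilyl)oxy]-12-[(4-methoxybenzyl)oxy]-8-[(triethylsilyl)oxy]elema-1,3,11(13)-trien-6-ol (C5–C8 substituents equatorial, C10 methyl axial) | C=C[C@]1(C)C[C@H](O[Si](CC)(CC)CC)[C@@H](C(=C)COCc2ccc(OC)cc2)[C@H](O)[C@H]1C(=C)CO[Si](c1ccccc1)(c1ccccc1)C(C)(C)C | intermediate
28 | (5R,6R,7R,8S,10S)-6-[(tert-butyldimethylsilyl)oxy]-15-[(tert-butyldiphenylsilyl)oxy]-12-[(4-methoxybenzyl)oxy]-8-[(triethylsilyl)oxy]elema-1,3,11(13)-triene | C=C[C@]1(C)C[C@H](O[Si](CC)(CC)CC)[C@@H](C(=C)COCc2ccc(OC)cc2)[C@H](O[Si](C)(C)C(C)(C)C)[C@H]1C(=C)CO[Si](c1ccccc1)(c1ccccc1)C(C)(C)C | intermediate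
29 | (5R,6R,7R,8S,10S)-6-[(tert-butyldimethylsilyl)oxy]-15-[(tert-butyldiphenylsilyl)oxy]-12-[(4-methoxybenzyl)oxy]elema-1,3,11(13)-trien-8-ol | C=C[C@]1(C)C[C@H](O)[C@@H](C(=C)COCc2ccc(OC)cc2)[C@H](O[Si](C)(C)C(C)(C)C)[C@H]1C(=C)CO[Si](c1ccccc1)(c1ccccc1)C(C)(C)C | intermediate
30 | ethyl 2-(hydroxymethyl)prop-2-enoate | C=C(CO)C(=O)OCC | starting material
31 | ethyl 2-({[tert-butyl(dimethyl)silyl]oxy}methyl)prop-2-enoate | C=C(CO[Si](C)(C)C(C)(C)C)C(=O)OCC | intermediate
32 | 2-({[tert-butyl(dimethyl)silyl]oxy}methyl)prop-2-enoic acid | C=C(CO[Si](C)(C)C(C)(C)C)C(=O)O | intermediate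
33 | 2-({[tert-butyl(dimethyl)silyl]oxy}methyl)prop-2-enoic 2,4,6-trichlorobenzoic anhydride | C=C(CO[Si](C)(C)C(C)(C)C)C(=O)OC(=O)c1c(Cl)cc(Cl)cc1Cl | intermediate
34 | (5R,6R,7R,8S,10S)-6-[(tert-butyldimethylsilyl)oxy]-15-[(tert-butyldiphenylsilyl)oxy]-12-[(4-methoxybenzyl)oxy]elema-1,3,11(13)-trien-8-yl 2-({[tert-butyl(dimethyl)silyl]oxy}methyl)prop-2-enoate | C=C[C@]1(C)C[C@H](OC(=O)C(=C)CO[Si](C)(C)C(C)(C)C)[C@@H](C(=C)COCc2ccc(OC)cc2)[C@H](O[Si](C)(C)C(C)(C)C)[C@H]1C(=C)CO[Si](c1ccccc1)(c1ccccc1)C(C)(C)C | intermediate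
35 | (5R,6R,7R,8S,10S)-6-[(tert-butyldimethylsilyl)oxy]-15-[(tert-butyldiphenylsilyl)oxy]-12-hydroxyelema-1,3,11(13)-trien-8-yl 2-({[tert-butyl(dimethyl)silyl]oxy}methyl)prop-2-enoate | C=C[C@]1(C)C[C@H](OC(=O)C(=C)CO[Si](C)(C)C(C)(C)C)[C@@H](C(=C)CO)[C@H](O[Si](C)(C)C(C)(C)C)[C@H]1C(=C)CO[Si](c1ccccc1)(c1ccccc1)C(C)(C)C | intermediate
36 | (5R,6R,7R,8S,10S)-6-[(tert-butyldimethylsilyl)oxy]-15-[(tert-butyldiphenylsilyl)oxy]-12-oxoelema-1,3,11(13)-trien-8-yl 2-({[tert-butyl(dimethyl)silyl]oxy}methyl)prop-2-enoate | C=C[C@]1(C)C[C@H](OC(=O)C(=C)CO[Si](C)(C)C(C)(C)C)[C@@H](C(=C)C=O)[C@H](O[Si](C)(C)C(C)(C)C)[C@H]1C(=C)CO[Si](c1ccccc1)(c1ccccc1)C(C)(C)C | intermediate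
37 | (5R,6R,7R,8S,10S)-6-[(tert-butyldimethylsilyl)oxy]-15-[(tert-butyldiphenylsilyl)oxy]-8-{[2-({[tert-butyl(dimethyl)silyl]oxy}methyl)prop-2-enoyl]oxy}elema-1,3,11(13)-trien-12-oic acid | C=C[C@]1(C)C[C@H](OC(=O)C(=C)CO[Si](C)(C)C(C)(C)C)[C@@H](C(=C)C(=O)O)[C@H](O[Si](C)(C)C(C)(C)C)[C@H]1C(=C)CO[Si](c1ccccc1)(c1ccccc1)C(C)(C)C | intermediate
38 | (5R,6R,7S,8S,10S)-6,15-dihydroxy-8-{[2-(hydroxymethyl)prop-2-enoyl]oxy}elema-1,3,11(13)-trien-12-oic acid (CNP0509685.1) | C=C[C@]1(C)C[C@H](OC(=O)C(=C)CO)[C@@H](C(=C)C(=O)O)[C@H](O)[C@H]1C(=C)CO | target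

## Step count and risks

Total: 24 steps. Longest linear sequence: 17 steps (1–3, 6–8, 12–18, 21–24).

**Step 6 (quaternary C10).** What may go wrong: the hindered Z trisubstituted alkenyl group is transferred slowly from boron to copper, so protodeboronation and linear SN2 substitution compete, and face discrimination at the γ,γ-disubstituted terminus may be incomplete. The fallback builds C10 by a sigmatropic shift and relies on the aldol auxiliary for the absolute configuration. It sets out from iodide 4: Stille coupling with (E)-3-(tributylstannyl)but-2-en-1-ol (Pd(PPh3)4, CuI, DMF) should give (2E,4Z)-dienol F1. Johnson–Claisen rearrangement (triethyl orthoacetate, cat. propionic acid, 120 °C) should deliver the acetate unit to the methyl-bearing alkene carbon and give racemic ester F2 with the quaternary carbon and its vinyl group. Reduction with i-Bu2AlH at −78 °C should give racemic aldehyde F3. The aldol of step 12 with enolate 22 should then give 23 together with its C10 epimer F4; these are diastereomers and are separated by chromatography. The fallback comes back to the route at 23.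

**Step 16 (ene ring closure).** What may go wrong: reaction through the chair with an axial aluminium-bound oxygen, so that the C6 epimer forms; partial epimerisation α to the aldehyde before ring closure is a second leak. The fallback replaces kinetic by thermodynamic control at C6. It sets out from 26: the cyclisation product containing the C6-epimeric alcohol F5 is oxidised (Dess–Martin periodinane, NaHCO3, CH2Cl2) to ketone F6, in which the C5 and C7 substituents stay equatorial. Electron-transfer reduction of F6 (SmI2, THF/H2O, 0 °C) should give the more stable equatorial alcohol. The fallback comes back at 27.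

**Step 21 (C8 acylation).** What may go wrong: DMAP adds to the activated acrylate and triggers oligomerisation faster than the hindered C8 hydroxyl is acylated. The fallback builds the acrylate on the ester instead of transferring it. It sets out from 29: carbodiimide coupling with diethylphosphonoacetic acid (EDC·HCl, cat. DMAP, CH2Cl2) should give phosphonoacetate F7. Aqueous formaldehyde and K2CO3 (hydroxymethylation followed by Horner–Wadsworth–Emmons methylenation) should give the 2-(hydroxymethyl)acrylate F8. Silylation (t-BuMe2SiCl, imidazole) brings the route back at 34.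

## Further compounds

F1 | step 6 | (2E,4Z)-6-{[tert-butyl(diphenyl)silyl]oxy}-3,5-dimethylhexa-2,4-dien-1-ol | OC/C=C(\C)/C=C(/C)CO[Si](c1ccccc1)(c1ccccc1)C(C)(C)C
F2 | step 6 | racemic ethyl (4Z)-6-{[tert-butyl(diphenyl)silyl]oxy}-3-ethenyl-3,5-dimethylhex-4-enoate | CCOC(=O)CC(C)(C=C)/C=C(/C)CO[Si](c1ccccc1)(c1ccccc1)C(C)(C)C
F3 | step 6 | racemic (4Z)-6-{[tert-butyl(diphenyl)silyl]oxy}-3-ethenyl-3,5-dimethylhex-4-enal | C=CC(C)(CC=O)/C=C(/C)CO[Si](c1ccccc1)(c1ccccc1)C(C)(C)C
F4 | step 6 | (5R)-epimer of aldol adduct 23 | C=C[C@@](/C=C(/C)CO[Si](c1ccccc1)(c1ccccc1)C(C)(C)C)(C)C[C@H](O)[C@@H](C(=C)COCc1ccc(OC)cc1)C(=O)N1[C@H](Cc2ccccc2)COC1=O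
F5 | step 16 | (5R,6S,7S,8S,10S)-epimer of cyclohexanol 27 (axial C6 hydroxyl) | C=C[C@]1(C)C[C@H](O[Si](CC)(CC)CC)[C@@H](C(=C)COCc2ccc(OC)cc2)[C@@H](O)[C@H]1C(=C)CO[Si](c1ccccc1)(c1ccccc1)C(C)(C)C
F6 | step 16 | (5R,7R,8S,10S)-15-[(tert-butyldiphenylsilyl)oxy]-12-[(4-methoxybenzyl)oxy]-8-[(triethylsilyl)oxy]elema-1,3,11(13)-trien-6-one | C=C[C@]1(C)C[C@H](O[Si](CC)(CC)CC)[C@@H](C(=C)COCc2ccc(OC)cc2)C(=O)[C@H]1C(=C)CO[Si](c1ccccc1)(c1ccccc1)C(C)(C)C
F7 | step 21 | C8 (diethoxyphosphoryl)acetate of 29 | C=C[C@]1(C)C[C@H](OC(=O)CP(=O)(OCC)OCC)[C@@H](C(=C)COCc2ccc(OC)cc2)[C@H](O[Si](C)(C)C(C)(C)C)[C@H]1C(=C)CO[Si](c1ccccc1)(c1ccccc1)C(C)(C)C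
F8 | step 21 | C8 2-(hydroxymethyl)prop-2-enoate of 29 | C=C[C@]1(C)C[C@H](OC(=O)C(=C)CO)[C@@H](C(=C)COCc2ccc(OC)cc2)[C@H](O[Si](C)(C)C(C)(C)C)[C@H]1C(=C)CO[Si](c1ccccc1)(c1ccccc1)C(C)(C)C
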